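## Retrosynthetic overview

1. Target ⇒ (3S,4S,7S,8S)-bis-epoxide of the 3E,7E-diene keto-lactone: one transannular, water-terminated epoxide-opening cascade forms the tetrahydrofuran C4–O–C7 bond and the C3/C8 hydroxyls (last ring).
2. α-Methylene ε-lactone ⇒ macrocycle carrying a C1 ethynyl group and the C12 tertiary hydroxyl: the acyl C16–O bond (with C15–C16) is made by palladium-catalysed carbonylative lactonisation with CO (second ring, new reaction).
3. 14-Membered carbocycle ⇒ acyclic chloro methyl ketone: C9–C10 bond by intramolecular ketone-enolate alkylation (first ring).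
4. Chain ⇒ E-C3=C4 by two stereoselective couplings on a 1,1-dibromoalkene (dienol-derived alkylborane, then MeZnCl); C1 by rhodium-catalysed asymmetric conjugate alkynylation of an enal.
5. C12 with C10–C14 ⇒ (R)-linalool (Wacker oxidation, cross-metathesis).

Atom labels C1–C20 follow cembrane numbering (C1 bears the acrylate, C11 is the ketone, C12 bears the lactone oxygen); in this numbering the target is (1R,3S,4R,7S,8R,12R).

Assumption: (R)-(−)-linalool (≥95% ee) and the L-fructose-derived enantiomer of the Shi ketone are taken as commercial, and (S)-DTBM-SEGPHOS is assumed to give the (3R)-β-alkynyl aldehyde (if the induction is opposite, the (R)-ligand is used).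

## Route

Step 1
Reactants: 1 (R)-(−)-linalool [(3R)-3,7-dimethylocta-1,6-dien-3-ol]
Product: 2 triethyl{[(3R)-3,7-dimethylocta-1,6-dien-3-yl]oxy}silane
Conditions: Et3SiOTf, 2,6-lutidine, CH2Cl2, −78 → 0 °C
Reagents that add atoms: triethylsilyl trifluoromethanesulfonate, CC[Si](CC)(CC)OS(=O)(=O)C(F)(F)F
Why: O-silylation with a silyl triflate masks the tertiary hydroxyl (which would otherwise add to the later enal) without touching the C–O bond of the stereocentre, so the (R)-centre of linalool is carried through as C12.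

Step 2
Reactants: 2 triethyl{[(3R)-3,7-dimethylocta-1,6-dien-3-yl]oxy}silane
Product: 3 (3R)-3,7-dimethyl-3-[(triethylsilyl)oxy]oct-6-en-2-one
Conditions: Pd(Quinox)Cl2 (Quinox = 2-(4,5-dihydro-1,3-oxazol-2-yl)quinoline, 5 mol%), AgSbF6 (12 mol%), aq. t-BuOOH, CH2Cl2, 0 → 23 °C
Reagents that add atoms: tert-butyl hydroperoxide, CC(C)(C)OO
Why: The peroxide-mediated Tsuji–Wacker oxidation is selective for the monosubstituted alkene of a protected allylic alcohol and gives the methyl ketone (C11=O, C10 methyl), leaving the trisubstituted alkene and the stereocentre alone.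

Step 3
Reactants: 3 (3R)-3,7-dimethyl-3-[(triethylsilyl)oxy]oct-6-en-2-one; 4 (2E)-but-2-enal (crotonaldehyde)
Product: 5 (2E,6R)-6-methyl-7-oxo-6-[(triethylsilyl)oxy]oct-2-enal
Conditions: second-generation Hoveyda–Grubbs catalyst RuCl2(H2IMes)(=CH–C6H4-2-O-i-Pr) (5 mol%), 4 (5 equiv), CH2Cl2, 40 °C
Reagents that add atoms: none
Why: Olefin cross-metathesis exchanges the isopropylidene end group for the electron-poor enal, which forms as the (E)-isomer and brings in C2 and C3.

Step 4
Reactants: 5 (2E,6R)-6-methyl-7-oxo-6-[(triethylsilyl)oxy]oct-2-enal; 6 ethynyltri(propan-2-yl)silane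
Product: 7 (3R,6R)-6-methyl-7-oxo-6-[(triethylsilyl)oxy]-3-{[tri(propan-2-yl)silyl]ethynyl}octanal
Conditions: [Rh(OAc)(C2H4)2]2 (3 mol%), (S)-DTBM-SEGPHOS (7 mol%), 6 (2 equiv), MeOH, 40 °C
Reagents that add atoms: none
Why: Rhodium-catalysed asymmetric conjugate alkynylation of an (E)-enal with a bulky silylacetylene (Hayashi-type 1,4-addition of an alkynyl–rhodium species in the chiral bisphosphine pocket) sets C1 as (R) under catalyst control, the remote C12 centre having no influence.

Step 5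
Reactants: 7 (3R,6R)-6-methyl-7-oxo-6-[(triethylsilyl)oxy]-3-{[tri(propan-2-yl)silyl]ethynyl}octanal
Product: 8 (3R,6R)-9,9-dibromo-3-methyl-3-[(triethylsilyl)oxy]-6-{[tri(propan-2-yl)silyl]ethynyl}non-8-en-2-one
Conditions: CBr4, PPh3, CH2Cl2, 0 °C
Reagents that add atoms: carbon tetrabromide, BrC(Br)(Br)Br
Why: Ramirez dibromo-olefination (first stage of the Corey–Fuchs sequence) converts only the aldehyde, the hindered α-quaternary ketone being inert to the ylide, and supplies C4 as a doubly addressable carbon.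

Step 6
Reactants: 9 prop-2-enal (acrolein); 10 ethyl 2-(triphenyl-λ5-phosphanylidene)propanoate
Product: 11 ethyl (2E)-2-methylpenta-2,4-dienoate
Conditions: CH2Cl2, 0 → 23 °C
Reagents that add atoms: none
Why: Wittig olefination with the stabilised α-methyl ylide gives the (E)-trisubstituted alkene that becomes C7=C8.

Step 7
Reactants: 11 ethyl (2E)-2-methylpenta-2,4-dienoate
Product: 12 (2E)-2-methylpenta-2,4-dien-1-ol
Conditions: i-Bu2AlH (2.2 equiv), CH2Cl2, −78 °C; aq. potassium sodium tartrate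
Reagents that add atoms: none
Why: DIBAL-H 1,2-reduction of the ester gives the allylic alcohol (C9) without changing the diene geometry.

Step 8
Reactants: 12 (2E)-2-methylpenta-2,4-dien-1-ol; 8 (3R,6R)-9,9-dibromo-3-methyl-3-[(triethylsilyl)oxy]-6-{[tri(propan-2-yl)silyl]ethynyl}non-8-en-2-one
Product: 14 (3R,6R,8Z,12E)-9-bromo-14-hydroxy-3,13-dimethyl-3-[(triethylsilyl)oxy]-6-{[tri(propan-2-yl)silyl]ethynyl}tetradeca-8,12-dien-2-one, via alkylborane 13 (not isolated)
Conditions: 12, 9-BBN-H (2.1 equiv), THF, 0 → 23 °C; then 8, Pd(dppf)Cl2 (5 mol%), AsPh3, Cs2CO3, DMF–THF–H2O, 23 °C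
Reagents that add atoms: none
Why: 9-BBN adds anti-Markovnikov to the terminal vinyl group only, and the B-alkyl Suzuki–Miyaura coupling of a 1,1-dibromoalkene takes place first at the bromide trans to the alkyl chain, so the new C4–C5 bond ends up trans to C2.

Step 9
Reactants: 14 (3R,6R,8Z,12E)-9-bromo-14-hydroxy-3,13-dimethyl-3-[(triethylsilyl)oxy]-6-{[tri(propan-2-yl)silyl]ethynyl}tetradeca-8,12-dien-2-one
Product: 15 (3R,6R,8E,12E)-14-hydroxy-3,9,13-trimethyl-3-[(triethylsilyl)oxy]-6-{[tri(propan-2-yl)silyl]ethynyl}tetradeca-8,12-dien-2-one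
Conditions: MeZnCl (3 equiv), Pd(P(t-Bu)3)2 (5 mol%), THF, 23 → 45 °C
Reagents that add atoms: methylzinc chloride, C[Zn]Cl
Why: Negishi coupling replaces the remaining alkenyl bromide by methyl with retention, which fixes the (E)-trisubstituted C3=C4 alkene.

Step 10
Reactants: 15 (3R,6R,8E,12E)-14-hydroxy-3,9,13-trimethyl-3-[(triethylsilyl)oxy]-6-{[tri(propan-2-yl)silyl]ethynyl}tetradeca-8,12-dien-2-one
Product: 16 (3R,6R,8E,12E)-14-chloro-3,9,13-trimethyl-3-[(triethylsilyl)oxy]-6-{[tri(propan-2-yl)silyl]ethynyl}tetradeca-8,12-dien-2-one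
Conditions: PPh3, N-chlorosuccinimide, THF, 0 → 23 °C
Reagents that add atoms: N-chlorosuccinimide, O=C1CCC(=O)N1Cl
Why: Appel-type chlorination converts the primary allylic alcohol into the chloride by SN2 displacement without allylic shift or loss of alkene geometry.

Step 11
Reactants: 16 (3R,6R,8E,12E)-14-chloro-3,9,13-trimethyl-3-[(triethylsilyl)oxy]-6-{[tri(propan-2-yl)silyl]ethynyl}tetradeca-8,12-dien-2-one
Product: 18 (4E,8E,11R,14R)-4,8,14-trimethyl-14-[(triethylsilyl)oxy]-11-{[tri(propan-2-yl)silyl]ethynyl}cyclotetradeca-4,8-dien-1-one, via lithium enolate 17 (not isolated)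
Conditions: LiN(SiMe3)2 (1.1 equiv), THF, −78 °C; then dilution to 0.002 M, DMPU, −78 → 23 °C
Reagents that add atoms: none
Why: The methyl ketone has a single enolisable position (C12 is quaternary), so one enolate forms and, under high dilution, displaces the primary allylic chloride (intramolecular enolate alkylation) to close the 14-membered carbocycle.

Step 12
Reactants: 18 (4E,8E,11R,14R)-4,8,14-trimethyl-14-[(triethylsilyl)oxy]-11-{[tri(propan-2-yl)silyl]ethynyl}cyclotetradeca-4,8-dien-1-one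
Product: 19 (4E,8E,11R,14R)-11-ethynyl-14-hydroxy-4,8,14-trimethylcyclotetradeca-4,8-dien-1-one
Conditions: Bu4NF (3 equiv), AcOH (3 equiv), THF, 0 → 23 °C
Reagents that add atoms: none
Why: Buffered fluoride desilylation cleaves both the Si–O and the Si–C(sp) bonds and leaves the α-ketol and the skipped alkenes untouched.

Step 13
Reactants: 19 (4E,8E,11R,14R)-11-ethynyl-14-hydroxy-4,8,14-trimethylcyclotetradeca-4,8-dien-1-one
Product: 20 (1R,3E,7E,12R)-4,8,12-trimethyl-15-methylidene-13-oxabicyclo[10.3.2]heptadeca-3,7-diene-11,14-dione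
Conditions: Pd(OAc)2 (5 mol%), 2-(diphenylphosphino)pyridine (20 mol%), MeSO3H (10 mol%), CO (20 bar), toluene (0.005 M), 50 °C
Reagents that add atoms: carbon monoxide, [C-]#[O+]
Why: Proposed new method: a cationic palladium hydride (from Pd(OAc)2, the pyridylphosphine and MeSO3H) adds Markovnikov to the terminal alkyne with the pyridyl nitrogen relaying the proton, CO inserts to give a 2-substituted acryloyl–palladium species, and the C12 tertiary hydroxyl, held within reach across the 14-membered ring, attacks the acyl group to close the α-methylene ε-lactone (C16–O bond) and return the hydride, with no stereocentre touched; the closest known reactions are the branched-selective alkoxycarbonylation of terminal alkynes with this catalyst type and the cyclocarbonylation of but-3-yn-1-ols and pent-4-yn-1-ols to five- and six-membered α-methylene lactones, whereas a seven-membered closure onto a tertiary α-ketol has not been shown.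

Step 14
Reactants: 20 (1R,3E,7E,12R)-4,8,12-trimethyl-15-methylidene-13-oxabicyclo[10.3.2]heptadeca-3,7-diene-11,14-dione
Product: 22 (1R,3S,4R,7S,8R,12R)-4,7-epoxy-3,8-dihydroxy-11-oxocembr-15(17)-en-16,12-olide (target CNP0266269.2), via bis-epoxide 21 (not isolated)
Conditions: L-fructose-derived Shi ketone (0.6 equiv), KHSO5 (as 2KHSO5·KHSO4·K2SO4), K2CO3, Bu4NHSO4, MeCN–CH2(OMe)2–aq. Na2B4O7 buffer (pH 10.5), 0 °C; then crude 21, camphorsulfonic acid (0.2 equiv), THF–H2O (4:1), 0 → 23 °C
Reagents that add atoms: potassium peroxymonosulfate, [K+].[O-]OS(=O)(=O)O; water, O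
Why: Shi epoxidation with the L-fructose-derived ketone gives the (S,S)-epoxide from each (E)-trisubstituted alkene by the spiro transition state (the acrylate is too electron-poor to react), and in the acid-catalysed transannular epoxide-opening cascade the 7,8-epoxide oxygen attacks protonated C4 with inversion (5-exo) and water opens the resulting epoxonium at tertiary C8 with inversion, which sets 3S,4R,7S,8R and the cis-tetrahydrofuran.

## Compound list

1 | (R)-(−)-linalool [(3R)-3,7-dimethylocta-1,6-dien-3-ol] | C=C[C@](C)(O)CCC=C(C)C | starting material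
2 | triethyl{[(3R)-3,7-dimethylocta-1,6-dien-3-yl]oxy}silane | C=C[C@](C)(O[Si](CC)(CC)CC)CCC=C(C)C | intermediate
3 | (3R)-3,7-dimethyl-3-[(triethylsilyl)oxy]oct-6-en-2-one | CC(=O)[C@](C)(O[Si](CC)(CC)CC)CCC=C(C)C | intermediate
4 | (2E)-but-2-enal | C/C=C/C=O | starting material
5 | (2E,6R)-6-methyl-7-oxo-6-[(triethylsilyl)oxy]oct-2-enal | CC(=O)[C@](C)(O[Si](CC)(CC)CC)CC/C=C/C=O | intermediate
6 | ethynyltri(propan-2-yl)silane | C#C[Si](C(C)C)(C(C)C)C(C)C | starting material
7 | (3R,6R)-6-methyl-7-oxo-6-[(triethylsilyl)oxy]-3-{[tri(propan-2-yl)silyl]ethynyl}octanal | CC(=O)[C@](C)(O[Si](CC)(CC)CC)CC[C@@H](C#C[Si](C(C)C)(C(C)C)C(C)C)CC=O | intermediate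
8 | (3R,6R)-9,9-dibromo-3-methyl-3-[(triethylsilyl)oxy]-6-{[tri(propan-2-yl)silyl]ethynyl}non-8-en-2-one | CC(=O)[C@](C)(O[Si](CC)(CC)CC)CC[C@@H](C#C[Si](C(C)C)(C(C)C)C(C)C)CC=C(Br)Br | intermediate
9 | prop-2-enal | C=CC=O | starting material
10 | ethyl 2-(triphenyl-λ5-phosphanylidene)propanoate | CCOC(=O)C(C)=P(c1ccccc1)(c1ccccc1)c1ccccc1 | starting material
11 | ethyl (2E)-2-methylpenta-2,4-dienoate | C=C/C=C(\C)C(=O)OCC | intermediate
12 | (2E)-2-methylpenta-2,4-dien-1-ol | C=C/C=C(\C)CO | intermediate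
13 | 9-{(3E)-5-[(9-borabicyclo[3.3.1]nonan-9-yl)oxy]-4-methylpent-3-en-1-yl}-9-borabicyclo[3.3.1]nonane | B1(C2CCCC1CCC2)CC/C=C(\C)COB1C2CCCC1CCC2 | intermediate (not isolated)
14 | (3R,6R,8Z,12E)-9-bromo-14-hydroxy-3,13-dimethyl-3-[(triethylsilyl)oxy]-6-{[tri(propan-2-yl)silyl]ethynyl}tetradeca-8,12-dien-2-one | CC(=O)[C@](C)(O[Si](CC)(CC)CC)CC[C@@H](C#C[Si](C(C)C)(C(C)C)C(C)C)C/C=C(\Br)CC/C=C(\C)CO | intermediate
15 | (3R,6R,8E,12E)-14-hydroxy-3,9,13-trimethyl-3-[(triethylsilyl)oxy]-6-{[tri(propan-2-yl)silyl]ethynyl}tetradeca-8,12-dien-2-one | CC(=O)[C@](C)(O[Si](CC)(CC)CC)CC[C@@H](C#C[Si](C(C)C)(C(C)C)C(C)C)C/C=C(\C)CC/C=C(\C)CO | intermediate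
16 | (3R,6R,8E,12E)-14-chloro-3,9,13-trimethyl-3-[(triethylsilyl)oxy]-6-{[tri(propan-2-yl)silyl]ethynyl}tetradeca-8,12-dien-2-one | CC(=O)[C@](C)(O[Si](CC)(CC)CC)CC[C@@H](C#C[Si](C(C)C)(C(C)C)C(C)C)C/C=C(\C)CC/C=C(\C)CCl | intermediate
17 | lithium (3R,6R,8E,12E)-14-chloro-3,9,13-trimethyl-3-[(triethylsilyl)oxy]-6-{[tri(propan-2-yl)silyl]ethynyl}tetradeca-1,8,12-trien-2-olate | [Li+].C=C([O-])[C@](C)(O[Si](CC)(CC)CC)CC[C@@H](C#C[Si](C(C)C)(C(C)C)C(C)C)C/C=C(\C)CC/C=C(\C)CCl | intermediate (not isolated)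
18 | (4E,8E,11R,14R)-4,8,14-trimethyl-14-[(triethylsilyl)oxy]-11-{[tri(propan-2-yl)silyl]ethynyl}cyclotetradeca-4,8-dien-1-one | C1C(=O)[C@](C)(O[Si](CC)(CC)CC)CC[C@@H](C#C[Si](C(C)C)(C(C)C)C(C)C)C/C=C(\C)CC/C=C(\C)C1 | intermediate
19 | (4E,8E,11R,14R)-11-ethynyl-14-hydroxy-4,8,14-trimethylcyclotetradeca-4,8-dien-1-one | C1C(=O)[C@](C)(O)CC[C@@H](C#C)C/C=C(\C)CC/C=C(\C)C1 | intermediate
20 | (1R,3E,7E,12R)-4,8,12-trimethyl-15-methylidene-13-oxabicyclo[10.3.2]heptadeca-3,7-diene-11,14-dione [(1R,3E,7E,12R)-11-oxocembra-3,7,15(17)-trien-16,12-olide] | C=C1C(=O)O[C@]2(C)CC[C@@H]1C/C=C(\C)CC/C=C(\C)CCC2=O | intermediate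
21 | (1R,3S,4S,7S,8S,12R)-3,4:7,8-diepoxy-11-oxocembr-15(17)-en-16,12-olide | C=C1C(=O)O[C@]2(C)CC[C@@H]1C[C@@H]3O[C@@]3(C)CC[C@@H]4O[C@@]4(C)CCC2=O | intermediate (not isolated)
22 | (1R,3S,4R,7S,8R,12R)-4,7-epoxy-3,8-dihydroxy-11-oxocembr-15(17)-en-16,12-olide (CNP0266269.2) | C=C1C(=O)O[C@]2(C)CC[C@@H]1C[C@H](O)[C@@]1(C)CC[C@H](O1)[C@](C)(O)CCC2=O | target

## Step count and weakest steps

Total: 14 steps. Longest linear sequence: 12 steps (steps 1–5 and 8–14, from (R)-linalool); steps 6–7 make the side fragment.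

**Step 13 (new carbonylative lactonisation).** The tertiary α-ketol is a weak nucleophile for the acyl–palladium species, so alkyne oligomerisation or palladium-hydride isomerisation of the skipped alkenes may win. Fallback with known reactions, setting out from 19 and coming back at 20: branched-selective methoxycarbonylation of the alkyne with the same catalyst in methanol (Pd(OAc)2, 2-(diphenylphosphino)pyridine, MeSO3H, CO, MeOH–toluene) gives methyl 2-[(1R,3E,7E,12R)-12-hydroxy-4,8,12-trimethyl-11-oxocyclotetradeca-3,7-dien-1-yl]prop-2-enoate F1. Me3SnOH (1,2-dichloroethane, 70 °C) then gives 2-[(1R,3E,7E,12R)-12-hydroxy-4,8,12-trimethyl-11-oxocyclotetradeca-3,7-dien-1-yl]prop-2-enoic acid F2. Yamaguchi lactonisation (2,4,6-trichlorobenzoyl chloride, Et3N; then DMAP, toluene, 80 °C, high dilution) closes the ε-lactone onto the tertiary hydroxyl to give 20.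

**Step 11 (macrocyclisation by ketone-enolate alkylation).** A simple lithium enolate may give O-alkylation, oligomers or elimination of the allylic chloride instead of the 14-membered ring. Fallback setting out from 15 and coming back at 18: methyl chloroformate and pyridine convert 15 into (2E,6E,9R,12R)-2,6,12-trimethyl-13-oxo-12-[(triethylsilyl)oxy]-9-{[tri(propan-2-yl)silyl]ethynyl}tetradeca-2,6-dien-1-yl methyl carbonate F3. Its lithium enolate (LiN(SiMe3)2, THF, −78 °C) is cyclised with Pd(PPh3)4 and 1,2-bis(diphenylphosphino)ethane under high dilution (23 → 50 °C). This is a Tsuji–Trost allylic alkylation: zerovalent palladium forms a π-allyl complex that the enolate attacks at its primary terminus, giving 18. The ring closure thus runs through π-allyl chemistry instead of SN2 displacement.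

**Step 14 (double Shi epoxidation and transannular cascade).** Three things can go wrong:
- Facial control on the macrocycle may be eroded, also by a dioxirane formed from the substrate's own C11 ketone.
- Water may open C4 first, which leads to the 7,8-epimeric tetrahydrofuran.
- Prolonged acid may move the lactone onto the C3 hydroxyl.

Fallback setting out from 20 and coming back at 22: run the Shi epoxidation alone and isolate 21, then trigger the cascade with BF3·OEt2 in dry CH2Cl2 at −78 °C. The C11 ketone oxygen, not external water, then terminates the cascade at C8 with the same inversion (ketone-terminated epoxide cascade). Quenching with aqueous NaHCO3 gives (1R,3S,4R,7S,8R,12R)-4,7:8,11-diepoxy-3,11-dihydroxycembr-15(17)-en-16,12-olide (the cyclic hemiketal of the target, C11 anomers) F4, which opens to 22 by ring–chain tautomerism in wet THF with pyridinium p-toluenesulfonate.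

Further compounds

F1 | step 13 | methyl 2-[(1R,3E,7E,12R)-12-hydroxy-4,8,12-trimethyl-11-oxocyclotetradeca-3,7-dien-1-yl]prop-2-enoate | C1C(=O)[C@](C)(O)CC[C@@H](C(=C)C(=O)OC)C/C=C(\C)CC/C=C(\C)C1
F2 | step 13 | 2-[(1R,3E,7E,12R)-12-hydroxy-4,8,12-trimethyl-11-oxocyclotetradeca-3,7-dien-1-yl]prop-2-enoic acid | C1C(=O)[C@](C)(O)CC[C@@H](C(=C)C(=O)O)C/C=C(\C)CC/C=C(\C)C1
F3 | step 11 | (2E,6E,9R,12R)-2,6,12-trimethyl-13-oxo-12-[(triethylsilyl)oxy]-9-{[tri(propan-2-yl)silyl]ethynyl}tetradeca-2,6-dien-1-yl methyl carbonate | CC(=O)[C@](C)(O[Si](CC)(CC)CC)CC[C@@H](C#C[Si](C(C)C)(C(C)C)C(C)C)C/C=C(\C)CC/C=C(\C)COC(=O)OC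
F4 | step 14 | (1R,3S,4R,7S,8R,12R)-4,7:8,11-diepoxy-3,11-dihydroxycembr-15(17)-en-16,12-olide (cyclic hemiketal of 22) | C=C1C(=O)O[C@]2(C)CC[C@@H]1C[C@H](O)[C@@]1(C)CC[C@H](O1)[C@@]3(C)CCC2(O)O3
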